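**Plan**

1. Retrosynthesis: the C2 tiglate and C13 acetate go on last; the lactone O–C8 bond (with C9–H) is cut to an iodolactonization of a C8=C9 alkene; C7–C11 and O5–C11 are cut together as a [2,3] shift of a malonate oxonium ylide on an oxygen-bridged C7=C8 alkene; C9–C10 and C1–C5 are cut together as an intramolecular 3-oxidopyrylium–alkene [5+2] cycloaddition.
2. Enabling feature: the five ring-B carbons C5–C6–C7–C8–C9 carry oxygen at C5 (the ether oxygen) and at C8 (the lactone oxygen), so they are a masked 3-oxidopyrylium (ring O between C5 and C9, oxide on C8); C5 is tied through C4–C3–C2 of ring A to the two-carbon unit C1=C10.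
3. Forward order: acyclic C2/C4 diol on a furan (from 2-acetylfuran, crotonaldehyde, MeMgBr) → pyranone → ring A (cyclopentane) and ring B (cycloheptane) closed at once as an 8-oxabicyclo[3.2.1]octenone → oxygen bridge moved from C9 to C11 (tetrahydrofuran) → γ-lactone → esters.
4. Stereochemistry: C2 by Sharpless kinetic resolution; C4 by chelate-controlled 1,3-induction; C1, C5, C10 (and transient C9) in the cycloaddition (tether geometry, E-alkene, facial bias from C2 and C4); C7 by the suprafacial [2,3] shift; C8 and C11 by the geometry of the cis-lactone closure.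

Key step: step 8

Remark: dimethyl diazomalonate (15) and tigloyl chloride (24) are taken as purchasable; step 2 keeps the slow-reacting enantiomer, so at most half of 3 is carried on.
Convention: guaiane numbering (ring A = C1–C5; ring B = C1, C5–C10; C14 on C10, C15 on C4, C11–C13 on C7). β is the face of ring B that carries H-1 in the target, α the face that carries the C5 oxygen; for ring A, β means cis to H-1.

Step 1
Reactants: 1 2-acetylfuran; 2 (E)-but-2-enal
Product: 3 rac-(E)-1-(furan-2-yl)-3-hydroxyhex-4-en-1-one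
Conditions: LiN(SiMe3)2, THF, −78 °C; then 2; aq. NH4Cl
Reagents that add atoms: none
Why: Directed crossed aldol addition, in which the kinetic lithium enolate of the methyl ketone adds 1,2 to the enal at low temperature; the carbinol centre forms as a racemate and is resolved in step 2.

Step 2
Reactants: 3 rac-(E)-1-(furan-2-yl)-3-hydroxyhex-4-en-1-one
Product: 4 (S,E)-1-(furan-2-yl)-3-hydroxyhex-4-en-1-one
Conditions: Ti(Oi-Pr)4 (cat.), D-(−)-diisopropyl tartrate, t-BuOOH (0.6 equiv), 4 Å molecular sieves, CH2Cl2, −20 °C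
Reagents that add atoms: none
Why: Sharpless kinetic resolution of a secondary (E)-allylic alcohol, in which the D-(−)-tartrate catalyst should epoxidise the (R)-enantiomer much faster, so that stopping just past half conversion leaves the (S)-alcohol (the future C2); the acylfuran is not a furylcarbinol and should not be oxidised.

Step 3
Reactants: 4 (S,E)-1-(furan-2-yl)-3-hydroxyhex-4-en-1-one
Product: 5 (2R,4S,E)-2-(furan-2-yl)hept-5-ene-2,4-diol
Conditions: MeMgBr (3.5 equiv), CH2Cl2/Et2O, −78 → −40 °C; aq. NH4Cl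
Reagents that add atoms: methylmagnesium bromide, C[Mg]Br
Why: Chelation-controlled Grignard addition (1,3-induction), in which the magnesium alkoxide of the secondary hydroxyl binds the ketone oxygen in a six-membered half-chair with the propenyl group pseudo-equatorial and a second MeMgBr should attack axially (the facial sense of a Narasaka–Prasad reduction), leaving the furyl group equatorial and setting the tertiary carbinol (future C4) as R.

Step 4
Reactants: 5 (2R,4S,E)-2-(furan-2-yl)hept-5-ene-2,4-diol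
Product: 6 2-[(2R,4S,E)-2,4-bis(triethylsilyloxy)hept-5-en-2-yl]furan
Conditions: Et3SiOTf (2.5 equiv), 2,6-lutidine, CH2Cl2, −78 → 0 °C
Reagents that add atoms: triethylsilyl trifluoromethanesulfonate, CC[Si](CC)(CC)OS(=O)(=O)C(F)(F)F
Why: Silyl ether formation with the silyl triflate, which is reactive enough for the tertiary carbinol, while the lutidine buffer and low temperature should prevent ionisation of the furyl carbinol; no stereocentre is touched.

Step 5
Reactants: 6 2-[(2R,4S,E)-2,4-bis(triethylsilyloxy)hept-5-en-2-yl]furan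
Product: 7 {5-[(2R,4S,E)-2,4-bis(triethylsilyloxy)hept-5-en-2-yl]furan-2-yl}methanol
Conditions: n-BuLi, THF, −78 → 0 °C; then (CH2O)n, −78 °C → rt; aq. NH4Cl
Reagents that add atoms: formaldehyde (from paraformaldehyde), C=O
Why: α-Lithiation of a 2-alkylfuran at its free C5 position followed by hydroxymethylation, the silyl ethers offering no C–H of comparable acidity; this carbon becomes C9.

Step 6
Reactants: 7 {5-[(2R,4S,E)-2,4-bis(triethylsilyloxy)hept-5-en-2-yl]furan-2-yl}methanol
Product: 8 6-hydroxy-6-[(2R,4S,E)-2,4-bis(triethylsilyloxy)hept-5-en-2-yl]-2H-pyran-3(6H)-one (both epimers at the ketal carbon)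
Conditions: VO(acac)2 (5 mol%), t-BuOOH, CH2Cl2, 0 °C → rt
Reagents that add atoms: tert-butyl hydroperoxide, CC(C)(C)OO
Why: Achmatowicz oxidative ring expansion, in which the vanadium alkylperoxide bound to the furfuryl hydroxyl oxidises only the furan (the propenyl group is not an allylic alcohol) and the hydroxy-enedione closes to the six-membered hemiketal; the ketal carbon forms as an epimer mixture that is erased in step 8.

Step 7
Reactants: 8 6-hydroxy-6-[(2R,4S,E)-2,4-bis(triethylsilyloxy)hept-5-en-2-yl]-2H-pyran-3(6H)-one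
Product: 9 6-acetoxy-6-[(2R,4S,E)-2,4-bis(triethylsilyloxy)hept-5-en-2-yl]-2H-pyran-3(6H)-one (both epimers)
Conditions: Ac2O, DMAP, pyridine, CH2Cl2, 0 °C → rt
Reagents that add atoms: acetic anhydride, CC(=O)OC(C)=O
Why: DMAP-catalysed acyl transfer to the anomeric hydroxyl installs the leaving group needed for pyrylium formation; both epimers serve.

Step 8
Reactants: 9 6-acetoxy-6-[(2R,4S,E)-2,4-bis(triethylsilyloxy)hept-5-en-2-yl]-2H-pyran-3(6H)-one
Product: 11 2β,4β-bis(triethylsilyloxy)-5α,9α-epoxy-1βH-guai-6-en-8-one (4α-methyl; 10β-methyl), via oxidopyrylium ylide 10 (not isolated)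
Conditions: DBU (1.5 equiv), MeCN (0.01 M), 60 °C
Reagents that add atoms: none
Why: DBU removes the proton on the carbon between the ring oxygen and the ketone (future C9) and acetate leaves from the ketal carbon (future C5), giving 3-oxidopyrylium ylide 10, whose C5 and C9 termini add suprafacially to the tethered (E)-propenyl group in a thermally allowed six-electron [5+2] cycloaddition. The closest known reaction type is the intramolecular oxidopyrylium–alkene cycloaddition of 6-acetoxy-2H-pyran-3(6H)-ones that carry the alkene on a three-atom tether. Ring A closes through the C1–C5 bond in the exo mode that the three-atom tether enforces, and ring B closes through the C9–C10 bond of the same concerted, asynchronous event, the pyran oxygen remaining as the C5–O–C9 bridge. C5 and C9 are set together on the face away from the alkene (bridge α), C1 by the exo tether (H-1 anti to the bridge, the trans C1/C5 relation of the target) and C10 by the E geometry of the alkene (methyl endo, cis to H-1). The step needs facial selectivity relative to C2 and C4: in the favoured transition state the C4 methyl should lie next to the ring oxygen and the C4 silyloxy group next to C6–H (least allylic strain, C–O dipoles opposed), and the C2 silyloxy group should lie anti to C10 on the forming cyclopentane, both preferences leading to the same diastereomer. High dilution and the fully substituted C4 (Thorpe–Ingold effect) should keep the ylide from dimerising.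

Step 9
Reactants: 11 2β,4β-bis(triethylsilyloxy)-5α,9α-epoxy-1βH-guai-6-en-8-one
Product: 13 2β,4β-bis(triethylsilyloxy)-5α,9α-epoxyguai-7-en-8-yl trifluoromethanesulfonate, via lithium enolate 12 (not isolated)
Conditions: LiBH(s-Bu)3, THF, −78 °C; then PhNTf2, −78 → 0 °C; aq. NH4Cl
Reagents that add atoms: N-phenylbis(trifluoromethanesulfonimide), FC(F)(F)S(=O)(=O)N(c1ccccc1)S(=O)(=O)C(F)(F)F
Why: Conjugate reduction of the β-unsubstituted enone by the hindered borohydride gives the C7=C8 enolate regiospecifically (C9 is a bridgehead), and O-triflation traps it; no stereocentre is formed.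

Step 10
Reactants: 13 2β,4β-bis(triethylsilyloxy)-5α,9α-epoxyguai-7-en-8-yl trifluoromethanesulfonate
Product: 14 2β,4β-bis(triethylsilyloxy)-5α,9α-epoxyguai-7-ene
Conditions: Pd(OAc)2 (5 mol%), PPh3 (10 mol%), HCO2H, n-Bu3N, DMF, 60 °C
Reagents that add atoms: none
Why: Palladium-catalysed formate reduction of an enol triflate (oxidative addition to zerovalent palladium, hydride transfer from formate, reductive elimination) replaces the triflate by hydrogen and leaves the C7=C8 alkene allylic to the bridging oxygen at C9.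

Step 11
Reactants: 14 2β,4β-bis(triethylsilyloxy)-5α,9α-epoxyguai-7-ene; 15 dimethyl diazomalonate
Product: 17 dimethyl 2β,4β-bis(triethylsilyloxy)-5α,11-epoxy-7βH-guai-8-ene-12,13-dioate, via oxonium ylide 16 (not isolated)
Conditions: Rh2(OAc)4 (2 mol%), ClCH2CH2Cl, 80 °C, 15 added slowly
Reagents that add atoms: none
Why: Proposed new method: the electrophilic rhodium carbene from 15 should be captured by the exposed lone pair of the bridging ether oxygen (ylides at the shielded silyl ether oxygens can only revert), and in ylide 16 the malonate carbanion sits over the O–C9–C8=C7 allyl unit, so a suprafacial [2,3]-sigmatropic shift should form C11–C7 on the α face, break O–C9 and move the alkene to C8=C9, transposing the bridge from C5/C9 to C5/C11 and setting C7 (H β); the closest known reaction type is the intermolecular rhodium-catalysed oxonium-ylide formation and [2,3] rearrangement of allyl ethers with diazo esters, not yet shown on a bridged 8-oxabicyclo[3.2.1]oct-2-ene; the symmetric malonate keeps C11 non-stereogenic here and has no β-hydrogen for a competing 1,2-shift.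

Step 12
Reactants: 17 dimethyl 2β,4β-bis(triethylsilyloxy)-5α,11-epoxy-7βH-guai-8-ene-12,13-dioate
Product: 19 9β-iodo-2β,4β-bis(triethylsilyloxy)-5α,11-epoxyguaian-12,8α-olid-13-oic acid, via dicarboxylic acid 18 (not isolated)
Conditions: LiOH, THF/MeOH/H2O, 40 °C; then NaHCO3 buffer (pH 8), I2, KI, 0 °C → rt, dark; Na2S2O3; HCl to pH 3
Reagents that add atoms: lithium hydroxide, [Li+].[OH-]; iodine, II
Why: Saponification followed by iodolactonization, in which only the carboxylate on the side of C11 that faces C8 can reach the iodonium ion and opens it anti in the 5-exo mode, setting C8 (oxygen α, cis to C11) and C9 (iodine β) and, by telling the two carboxyl groups apart, fixing C11.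

Step 13
Reactants: 19 9β-iodo-2β,4β-bis(triethylsilyloxy)-5α,11-epoxyguaian-12,8α-olid-13-oic acid
Product: 20 13-hydroxy-9β-iodo-2β,4β-bis(triethylsilyloxy)-5α,11-epoxyguaian-12,8α-olide
Conditions: BH3·SMe2, THF, 0 °C → rt; MeOH
Reagents that add atoms: none
Why: Borane reduction of a carboxylic acid (through the acyloxyborane) is much faster than reduction of the lactone, so the C13 primary alcohol should form while the iodide, lactone and silyl ethers stay; running this before the radical step avoids heating a malonic half-acid.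

Step 14
Reactants: 20 13-hydroxy-9β-iodo-2β,4β-bis(triethylsilyloxy)-5α,11-epoxyguaian-12,8α-olide
Product: 21 13-hydroxy-2β,4β-bis(triethylsilyloxy)-5α,11-epoxyguaian-12,8α-olide
Conditions: Bu3SnH, AIBN (cat.), PhMe, 80 °C
Reagents that add atoms: none
Why: Radical-chain dehalogenation (the stannyl radical abstracts iodine and the C9 radical takes hydrogen from Bu3SnH) turns C9 into a methylene group without touching any other centre.

Step 15
Reactants: 21 13-hydroxy-2β,4β-bis(triethylsilyloxy)-5α,11-epoxyguaian-12,8α-olide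
Product: 22 13-acetoxy-2β,4β-bis(triethylsilyloxy)-5α,11-epoxyguaian-12,8α-olide
Conditions: Ac2O, pyridine, DMAP (cat.), CH2Cl2, rt
Reagents that add atoms: acetic anhydride, CC(=O)OC(C)=O
Why: DMAP-catalysed acetylation of the only free hydroxyl (primary, neopentyl-type).

Step 16
Reactants: 22 13-acetoxy-2β,4β-bis(triethylsilyloxy)-5α,11-epoxyguaian-12,8α-olide
Product: 23 13-acetoxy-2β,4β-dihydroxy-5α,11-epoxyguaian-12,8α-olide
Conditions: HF·pyridine, pyridine/THF, 0 °C → rt
Reagents that add atoms: none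
Why: Fluoride-driven cleavage of both triethylsilyl ethers (Si–F bond formation) under buffered conditions that should leave the acetate, lactone and bridging ether intact.

Step 17
Reactants: 23 13-acetoxy-2β,4β-dihydroxy-5α,11-epoxyguaian-12,8α-olide; 24 tigloyl chloride
Product: 25 CNP0112086.1 (13-acetoxy-4β-hydroxy-2β-tigloyloxy-5α,11-epoxyguaian-12,8α-olide)
Conditions: 24 (1.5 equiv), DMAP, pyridine, CH2Cl2, 0 °C → rt
Reagents that add atoms: none
Why: DMAP-catalysed acylation with the acid chloride should be selective for the secondary C2 hydroxyl over the tertiary C4 hydroxyl flanked by the quaternary C5; the E (tiglate) geometry is the stable one and is retained.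

**Compound list**

1 | 2-acetylfuran | CC(=O)c1ccco1 | starting material
2 | (E)-but-2-enal (crotonaldehyde) | C/C=C/C=O | starting material
3 | rac-(E)-1-(furan-2-yl)-3-hydroxyhex-4-en-1-one | C/C=C/C(O)CC(=O)c1ccco1 | intermediate
4 | (S,E)-1-(furan-2-yl)-3-hydroxyhex-4-en-1-one | C/C=C/[C@@H](O)CC(=O)c1ccco1 | intermediate
5 | (2R,4S,E)-2-(furan-2-yl)hept-5-ene-2,4-diol | C/C=C/[C@@H](O)C[C@@](C)(O)c1ccco1 | intermediate
6 | 2-[(2R,4S,E)-2,4-bis(triethylsilyloxy)hept-5-en-2-yl]furan | C/C=C/[C@@H](O[Si](CC)(CC)CC)C[C@@](C)(O[Si](CC)(CC)CC)c1ccco1 | intermediate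
7 | {5-[(2R,4S,E)-2,4-bis(triethylsilyloxy)hept-5-en-2-yl]furan-2-yl}methanol | C/C=C/[C@@H](O[Si](CC)(CC)CC)C[C@@](C)(O[Si](CC)(CC)CC)c1ccc(CO)o1 | intermediate
8 | 6-hydroxy-6-[(2R,4S,E)-2,4-bis(triethylsilyloxy)hept-5-en-2-yl]-2H-pyran-3(6H)-one (epimers at C6) | C/C=C/[C@@H](O[Si](CC)(CC)CC)C[C@@](C)(O[Si](CC)(CC)CC)C1(O)C=CC(=O)CO1 | intermediate
9 | 6-acetoxy-6-[(2R,4S,E)-2,4-bis(triethylsilyloxy)hept-5-en-2-yl]-2H-pyran-3(6H)-one (epimers at C6) | C/C=C/[C@@H](O[Si](CC)(CC)CC)C[C@@](C)(O[Si](CC)(CC)CC)C1(OC(C)=O)C=CC(=O)CO1 | intermediate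
10 | 6-[(2R,4S,E)-2,4-bis(triethylsilyloxy)hept-5-en-2-yl]pyrylium-3-olate (oxidopyrylium ylide) | C/C=C/[C@@H](O[Si](CC)(CC)CC)C[C@@](C)(O[Si](CC)(CC)CC)c1ccc([O-])c[o+]1 | intermediate
11 | 2β,4β-bis(triethylsilyloxy)-5α,9α-epoxy-1βH-guai-6-en-8-one | CC[Si](CC)(CC)O[C@H]1C[C@@](C)(O[Si](CC)(CC)CC)[C@@]23C=CC(=O)[C@H](O3)[C@@H](C)[C@H]12 | intermediate
12 | lithium C7=C8 enolate of the 6,7-dihydro ketone | CC[Si](CC)(CC)O[C@H]1C[C@@](C)(O[Si](CC)(CC)CC)[C@@]23CC=C(O[Li])[C@H](O3)[C@@H](C)[C@H]12 | intermediate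
13 | 2β,4β-bis(triethylsilyloxy)-5α,9α-epoxyguai-7-en-8-yl trifluoromethanesulfonate | CC[Si](CC)(CC)O[C@H]1C[C@@](C)(O[Si](CC)(CC)CC)[C@@]23CC=C(OS(=O)(=O)C(F)(F)F)[C@H](O3)[C@@H](C)[C@H]12 | intermediate
14 | 2β,4β-bis(triethylsilyloxy)-5α,9α-epoxyguai-7-ene | CC[Si](CC)(CC)O[C@H]1C[C@@](C)(O[Si](CC)(CC)CC)[C@@]23CC=C[C@H](O3)[C@@H](C)[C@H]12 | intermediate
15 | dimethyl diazomalonate | COC(=O)C(=[N+]=[N-])C(=O)OC | starting material
16 | oxonium ylide on the bridging oxygen of 14 | CC[Si](CC)(CC)O[C@H]1C[C@@](C)(O[Si](CC)(CC)CC)[C@@]23CC=C[C@H]([O+]3[C-](C(=O)OC)C(=O)OC)[C@@H](C)[C@H]12 | intermediate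
17 | dimethyl 2β,4β-bis(triethylsilyloxy)-5α,11-epoxy-7βH-guai-8-ene-12,13-dioate | CC[Si](CC)(CC)O[C@H]1C[C@@](C)(O[Si](CC)(CC)CC)[C@@]23C[C@@H](C=C[C@@H](C)[C@H]12)C(C(=O)OC)(C(=O)OC)O3 | intermediate
18 | 2β,4β-bis(triethylsilyloxy)-5α,11-epoxy-7βH-guai-8-ene-12,13-dioic acid | CC[Si](CC)(CC)O[C@H]1C[C@@](C)(O[Si](CC)(CC)CC)[C@@]23C[C@@H](C=C[C@@H](C)[C@H]12)C(C(=O)O)(C(=O)O)O3 | intermediate
19 | 9β-iodo-2β,4β-bis(triethylsilyloxy)-5α,11-epoxyguaian-12,8α-olid-13-oic acid | CC[Si](CC)(CC)O[C@H]1C[C@@](C)(O[Si](CC)(CC)CC)[C@@]23C[C@H]4[C@@H]([C@@H](I)[C@@H](C)[C@H]12)OC(=O)[C@@]4(C(=O)O)O3 | intermediate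
20 | 13-hydroxy-9β-iodo-2β,4β-bis(triethylsilyloxy)-5α,11-epoxyguaian-12,8α-olide | CC[Si](CC)(CC)O[C@H]1C[C@@](C)(O[Si](CC)(CC)CC)[C@@]23C[C@H]4[C@@H]([C@@H](I)[C@@H](C)[C@H]12)OC(=O)[C@@]4(CO)O3 | intermediate
21 | 13-hydroxy-2β,4β-bis(triethylsilyloxy)-5α,11-epoxyguaian-12,8α-olide | CC[Si](CC)(CC)O[C@H]1C[C@@](C)(O[Si](CC)(CC)CC)[C@@]23C[C@H]4[C@@H](C[C@@H](C)[C@H]12)OC(=O)[C@@]4(CO)O3 | intermediate
22 | 13-acetoxy-2β,4β-bis(triethylsilyloxy)-5α,11-epoxyguaian-12,8α-olide | CC[Si](CC)(CC)O[C@H]1C[C@@](C)(O[Si](CC)(CC)CC)[C@@]23C[C@H]4[C@@H](C[C@@H](C)[C@H]12)OC(=O)[C@@]4(COC(C)=O)O3 | intermediate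
23 | 13-acetoxy-2β,4β-dihydroxy-5α,11-epoxyguaian-12,8α-olide | O[C@H]1C[C@@](C)(O)[C@@]23C[C@H]4[C@@H](C[C@@H](C)[C@H]12)OC(=O)[C@@]4(COC(C)=O)O3 | intermediate
24 | tigloyl chloride, (E)-2-methylbut-2-enoyl chloride | C/C=C(\C)C(Cl)=O | starting material
25 | CNP0112086.1 | C/C=C(\C)C(=O)O[C@H]1C[C@@](C)(O)[C@@]23C[C@H]4[C@@H](C[C@@H](C)[C@H]12)OC(=O)[C@@]4(COC(C)=O)O3 | target

**Count and risks**

Total step count: 17. Longest linear sequence: 17 steps (from 1 and 2).

Step 11 (Proposed new method). The carbene may fail to engage the hindered bridging oxygen and be lost to dimerisation or C–H insertion, or the ylide may take a Stevens 1,2-shift or find the [2,3] geometry too strained. The fallback uses known reactions only, sets out from 11 and returns at 21. Conjugate reduction of 11 with LiBH(s-Bu)3 and alkylation of the enolate with methyl bromoacetate, from the face of the oxygen bridge (the other face is screened by the C1–C10 bridge and its endo methyl), should give the 7α-(methoxycarbonylmethyl) ketone F1. SmI2 in THF/MeOH cleaves the α-alkoxy C9–O bond to the C5-hydroxy ketone F2. LiBH(s-Bu)3 reduces C8 from the face opposite the side chain and the cis hydroxy ester closes to the hydroxy lactone F3. The lactone enolate (LiN(SiMe3)2, 2 equiv) is brominated with CBr4 on the face away from C6 to give the α-bromo lactone F4. AgOTf with 2,6-lutidine closes the O5–C11 bond by intramolecular displacement with inversion, giving the ether lactone F5. Its enolate (LiN(i-Pr)2) is hydroxymethylated with formaldehyde on the open face to give 21.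

Step 8. The ketal carbon sits next to the fully substituted C4, so hemiketal closure or its acetylation (steps 6 and 7) may fail and the pyrylium never form; the ylide may also dimerise, or add with poor facial selectivity. The fallback forms the same two bonds by a carbonyl-ylide cycloaddition, sets out from 6 and returns at 13. Oxidation of the free furan position of 6 with NaClO2/NaH2PO4 opens the ring to the (Z)-4-oxo-2-enoic acid F6. Zn in AcOH reduces the enedione alkene to the keto acid F7. The mixed anhydride (i-BuOCOCl, N-methylmorpholine) and CH2N2 give the diazoketone F8. Rh2(OAc)4 generates the carbene at C9, the C5 ketone oxygen closes the six-membered carbonyl ylide, and intramolecular 1,3-dipolar cycloaddition to the propenyl group gives the saturated oxa-bridged ketone F9 with the same exo-tether geometry. KN(SiMe3)2 and PhNTf2 convert F9 into 13.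

Step 3. The methyl addition may show poor facial selectivity, or the β-alkoxido ketone may undergo retro-aldol cleavage or enolisation. The fallback sets both centres under reagent control, sets out from 1 and returns at 6. Asymmetric allylboration of 1 (allyl-B(Oi-Pr)2 with the enantiomer of 3,3'-dibromo-BINOL that delivers the R carbinol) gives the tertiary homoallylic alcohol F10. Et3SiOTf gives the silyl ether F11. Wacker oxidation (PdCl2, CuCl, O2, DMF/H2O) gives the methyl ketone F12. Aldol addition of its kinetic enolate (LiN(SiMe3)2) to acetaldehyde gives the β-hydroxy ketone F13, and dehydration (MsCl, Et3N) gives the (E)-enone F14. Corey–Bakshi–Shibata reduction with the (R)-methyl oxazaborolidine and BH3·SMe2 gives the (S)-allylic alcohol F15, and Et3SiOTf then gives 6.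

**Further compounds**

F1 | step 11 | 7α-(methoxycarbonylmethyl)-2β,4β-bis(triethylsilyloxy)-5α,9α-epoxyguaian-8-one | CC[Si](CC)(CC)O[C@H]1C[C@@](C)(O[Si](CC)(CC)CC)[C@@]23C[C@H](CC(=O)OC)C(=O)[C@H](O3)[C@@H](C)[C@H]12
F2 | step 11 | methyl ester of the 5α-hydroxy-8-oxo acid (C9–O cleaved) | CC[Si](CC)(CC)O[C@H]1C[C@@](C)(O[Si](CC)(CC)CC)[C@@]2(O)C[C@H](CC(=O)OC)C(=O)C[C@@H](C)[C@H]12
F3 | step 11 | 5α-hydroxy-2β,4β-bis(triethylsilyloxy)guaian-12,8α-olide (C13 absent) | CC[Si](CC)(CC)O[C@H]1C[C@@](C)(O[Si](CC)(CC)CC)[C@@]2(O)C[C@@H]3CC(=O)O[C@@H]3C[C@@H](C)[C@H]12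
F4 | step 11 | 11-bromo derivative of F3 (bromine cis to H-7) | CC[Si](CC)(CC)O[C@H]1C[C@@](C)(O[Si](CC)(CC)CC)[C@@]2(O)C[C@@H]3[C@@H](Br)C(=O)O[C@@H]3C[C@@H](C)[C@H]12
F5 | step 11 | 2β,4β-bis(triethylsilyloxy)-5α,11-epoxy-13-norguaian-12,8α-olide | CC[Si](CC)(CC)O[C@H]1C[C@@](C)(O[Si](CC)(CC)CC)[C@@]23C[C@H]4[C@@H](C[C@@H](C)[C@H]12)OC(=O)[C@H]4O3
F6 | step 8 | (2Z,5R,7S,8E)-5-methyl-4-oxo-5,7-bis(triethylsilyloxy)deca-2,8-dienoic acid | C/C=C/[C@@H](O[Si](CC)(CC)CC)C[C@@](C)(O[Si](CC)(CC)CC)C(=O)/C=C\C(=O)O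
F7 | step 8 | (5R,7S,E)-5-methyl-4-oxo-5,7-bis(triethylsilyloxy)dec-8-enoic acid | C/C=C/[C@@H](O[Si](CC)(CC)CC)C[C@@](C)(O[Si](CC)(CC)CC)C(=O)CCC(=O)O
F8 | step 8 | diazomethyl ketone of F7 | C/C=C/[C@@H](O[Si](CC)(CC)CC)C[C@@](C)(O[Si](CC)(CC)CC)C(=O)CCC(=O)C=[N+]=[N-]
F9 | step 8 | 2β,4β-bis(triethylsilyloxy)-5α,9α-epoxy-1βH-guaian-8-one | CC[Si](CC)(CC)O[C@H]1C[C@@](C)(O[Si](CC)(CC)CC)[C@@]23CCC(=O)[C@H](O3)[C@@H](C)[C@H]12
F10 | step 3 | (R)-2-(furan-2-yl)pent-4-en-2-ol | C=CC[C@@](C)(O)c1ccco1
F11 | step 3 | triethylsilyl ether of F10 | C=CC[C@@](C)(O[Si](CC)(CC)CC)c1ccco1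
F12 | step 3 | (R)-4-(furan-2-yl)-4-(triethylsilyloxy)pentan-2-one | CC(=O)C[C@@](C)(O[Si](CC)(CC)CC)c1ccco1
F13 | step 3 | (6R)-6-(furan-2-yl)-2-hydroxy-6-(triethylsilyloxy)heptan-4-one (epimers at C2) | CC(O)CC(=O)C[C@@](C)(O[Si](CC)(CC)CC)c1ccco1
F14 | step 3 | (R,E)-6-(furan-2-yl)-6-(triethylsilyloxy)hept-2-en-4-one | C/C=C/C(=O)C[C@@](C)(O[Si](CC)(CC)CC)c1ccco1
F15 | step 3 | (2R,4S,E)-2-(furan-2-yl)-2-(triethylsilyloxy)hept-5-en-4-ol | C/C=C/[C@@H](O)C[C@@](C)(O[Si](CC)(CC)CC)c1ccco1
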